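The flavanone is cut at the aryl ether bond O1–C8a. O1 joins the C2 stereocentre to the A-ring carbon C8a, so ring C can be closed on the aromatic side and no bond at C2 is ever broken. One palladium-catalysed O-arylation therefore forms O1–C8a and the pyran ring with retention. Its precursor is an open-chain (1S)-1,3-diarylpropane-1,3-diol: free S carbinol at the future C2 (set by CBS reduction), the future C4 oxygen capped as a migration-resistant TIPS ether, and a fully substituted 2-bromo-diprenyl-bis(MOM) A ring. Desilylation, oxidation at C4 and MOM removal finish the synthesis.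

Key step: step 13

Remark (stereochemistry): the carbon that becomes C4 is made racemic in step 10 and carried as both epimers through 15–19, because step 15 turns it into the carbonyl; the SMILES of these compounds leave it undefined.
Remark (B ring): ring B needs OH at C3′, OMe at C4′ and prenyl at C5′; a 5-bromovanillin-type aldehyde has OMe and OH the other way round, so the bromocatechol aldehyde 1 is methylated selectively at O4 instead.
Remark (materials): 1, 4 and 8 are taken as catalogue compounds.

Step 1
Reactants: 1 3-bromo-4,5-dihydroxybenzaldehyde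
Product: 2 3-bromo-5-hydroxy-4-methoxybenzaldehyde
Conditions: MeI (1.05 equiv), Li2CO3 (1.2 equiv), DMF, 40 °C
Reagents that add atoms: methyl iodide, CI
Why: Williamson etherification under acidity control: the hydroxyl para to the formyl group and ortho to bromine is the more acidic one, so the weak base forms only that phenoxide and one equivalent of methyl iodide should cap O4 while the meta hydroxyl stays free.

Step 2
Reactants: 2 3-bromo-5-hydroxy-4-methoxybenzaldehyde
Product: 3 3-bromo-4-methoxy-5-(methoxymethoxy)benzaldehyde
Conditions: MOMCl (1.5 equiv), iPr2NEt (2 equiv), CH2Cl2, 0 °C → rt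
Reagents that add atoms: chloromethyl methyl ether, COCCl
Why: Standard methoxymethyl etherification of the remaining phenol gives an acetal that is stable to the organometallics, bases, fluoride and oxidants used later and is cleaved only by acid in the last step.

Step 3
Reactants: 3 3-bromo-4-methoxy-5-(methoxymethoxy)benzaldehyde; 4 tributyl(3-methylbut-2-en-1-yl)stannane
Product: 5 4-methoxy-3-(methoxymethoxy)-5-(3-methylbut-2-en-1-yl)benzaldehyde
Conditions: 4 (1.3 equiv), Pd(PPh3)4 (5 mol%), DMF, 90 °C
Reagents that add atoms: none
Why: Stille coupling of the aryl bromide: the allylic stannane does not add to the free aldehyde (an allylboron or allylzinc reagent would), and reductive elimination from the aryl(η3-prenyl)palladium intermediate at the unsubstituted allyl terminus should give the linear prenyl arene.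

Step 4
Reactants: 5 4-methoxy-3-(methoxymethoxy)-5-(3-methylbut-2-en-1-yl)benzaldehyde
Product: 6 rac-1-[4-methoxy-3-(methoxymethoxy)-5-(3-methylbut-2-en-1-yl)phenyl]ethan-1-ol
Conditions: MeMgBr (1.3 equiv), THF, 0 °C; H2O quench
Reagents that add atoms: methylmagnesium bromide, C[Mg]Br
Why: Grignard addition to the aldehyde; the new carbinol stereocentre is formed as a racemate and is removed by the oxidation in step 5.

Step 5
Reactants: 6 rac-1-[4-methoxy-3-(methoxymethoxy)-5-(3-methylbut-2-en-1-yl)phenyl]ethan-1-ol
Product: 7 1-[4-methoxy-3-(methoxymethoxy)-5-(3-methylbut-2-en-1-yl)phenyl]ethan-1-one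
Conditions: Dess–Martin periodinane (1.3 equiv), NaHCO3, CH2Cl2, 0 °C → rt
Reagents that add atoms: none
Why: Dess–Martin oxidation of the secondary benzylic alcohol to the methyl ketone under buffered, non-acidic conditions that leave the prenyl alkene and the MOM acetal untouched.

Step 6
Reactants: 8 5-bromoresorcinol
Product: 10 2-bromo-4,6-dihydroxybenzaldehyde, via aryl iminium chloride 9 (not isolated)
Conditions: POCl3 (1.2 equiv), DMF (1.5 equiv), MeCN, −15 °C → rt; then H2O, 50 °C
Reagents that add atoms: N,N-dimethylformamide, CN(C)C=O; water, O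
Why: Vilsmeier–Haack formylation: the chloroiminium electrophile attacks the resorcinol para to one hydroxyl and ortho to the other (the orcinol-type position next to bromine, not the more hindered carbon between the two hydroxyls), and water hydrolyses the iminium salt to the aldehyde.

Step 7
Reactants: 10 2-bromo-4,6-dihydroxybenzaldehyde
Product: 11 2-bromo-4,6-dihydroxy-3,5-diiodobenzaldehyde
Conditions: NIS (2.1 equiv), TsOH·H2O (10 mol%), MeCN, 0 °C → rt
Reagents that add atoms: N-iodosuccinimide, O=C1CCC(=O)N1I
Why: Electrophilic aromatic iodination: the only two ring hydrogens left are each ortho or para to both hydroxyl groups, so two equivalents of N-iodosuccinimide should iodinate exactly the two carbons that will carry the prenyl groups.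

Step 8
Reactants: 11 2-bromo-4,6-dihydroxy-3,5-diiodobenzaldehyde
Product: 12 2-bromo-3,5-diiodo-4,6-bis(methoxymethoxy)benzaldehyde
Conditions: NaH (2.4 equiv), MOMCl (2.6 equiv), DMF, 0 °C → rt
Reagents that add atoms: chloromethyl methyl ether, COCCl
Why: Williamson-type MOM etherification of both acidic iodophenols via their sodium phenoxides, which also overcomes the hydrogen bond of the hydroxyl next to the formyl group.

Step 9
Reactants: 12 2-bromo-3,5-diiodo-4,6-bis(methoxymethoxy)benzaldehyde; 4 tributyl(3-methylbut-2-en-1-yl)stannane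
Product: 13 2-bromo-4,6-bis(methoxymethoxy)-3,5-bis(3-methylbut-2-en-1-yl)benzaldehyde
Conditions: 4 (2.4 equiv), Pd2(dba)3 (5 mol%), AsPh3 (20 mol%), DMF, 50 °C
Reagents that add atoms: none
Why: Chemoselective twofold Stille coupling: triphenylarsine-ligated palladium(0) inserts into the two C–I bonds far faster than into the C–Br bond at 50 °C, the stannane is inert to the aldehyde, and linear prenyl transfer is expected as in step 3, so the bromine needed for the ring closure should survive.

Step 10
Reactants: 7 1-[4-methoxy-3-(methoxymethoxy)-5-(3-methylbut-2-en-1-yl)phenyl]ethan-1-one; 13 2-bromo-4,6-bis(methoxymethoxy)-3,5-bis(3-methylbut-2-en-1-yl)benzaldehyde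
Product: 15 racemic β-hydroxy ketone (aldol adduct of 7 and 13; full name in the list), via lithium enolate 14 (not isolated)
Conditions: 7 (1.2 equiv), LDA (1.15 equiv), THF, −78 °C, 30 min; then 13, −78 °C; AcOH quench at −78 °C
Reagents that add atoms: none
Why: Lithium enolate aldol addition: the kinetic enolate of methyl ketone 7 adds to the non-enolisable, ortho,ortho′-disubstituted aldehyde 13 at −78 °C and the cold acidic quench prevents retro-aldol reaction and dehydration; the new carbinol (future C4) is formed as a racemate on purpose because it is oxidised to the carbonyl in step 15.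

Step 11
Reactants: 15 racemic β-hydroxy ketone
Product: 16 racemic β-(triisopropylsilyloxy) ketone (full name in the list)
Conditions: TIPSOTf (1.5 equiv), 2,6-lutidine (3 equiv), CH2Cl2, −40 → 0 °C
Reagents that add atoms: triisopropylsilyl trifluoromethanesulfonate, CC(C)[Si](C(C)C)(C(C)C)OS(=O)(=O)C(F)(F)F
Why: Silylation of the hindered benzylic hydroxyl with the reactive silyl triflate and a non-nucleophilic pyridine base at low temperature, where the aryl MOM acetals and the ketone should not react; TIPS is chosen because it does not migrate between 1,3-related oxygens under base.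

Step 12
Reactants: 16 racemic β-(triisopropylsilyloxy) ketone
Product: 17 (1S)-bromo alcohol, the cyclisation precursor (both C3 epimers; full name in the list)
Conditions: (R)-2-methyl-CBS-oxazaborolidine (0.5 equiv), catecholborane (2 equiv), toluene, −78 → −40 °C; MeOH, then aqueous work-up
Reagents that add atoms: none
Why: Corey–Bakshi–Shibata reduction: the aryl ketone binds the (R)-oxazaborolidine with the B-ring aryl as the large and the CH2 chain as the small substituent, so hydride from catecholborane (unreactive toward the prenyl alkenes at this temperature) is delivered to the Re face and should give the S carbinol at the future C2 by catalyst control in both C3 epimers.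

Step 13
Reactants: 17 (1S)-bromo alcohol
Product: 18 (2S)-flavan-4-ol TIPS ether (both C4 epimers; full name in the list)
Conditions: RockPhos Pd G3 (10 mol%), Cs2CO3 (2 equiv), toluene, 90 °C
Reagents that add atoms: none
Why: Monoligated Pd(0) inserts into the C8a–Br bond, the S carbinol oxygen binds and is deprotonated by carbonate to give a seven-membered aryl(alkoxo)palladacycle, and C–O reductive elimination releases the aryl ether and Pd(0). The closest known reaction type is the palladium-catalysed intramolecular O-arylation of secondary alcohols with aryl bromides (Buchwald–Hartwig-type etherification) that gives chromans. Ring C closes as a six-membered ring, formally a 6-exo attack of the alkoxide oxygen on the ipso carbon C8a. No stereocentre is created: C2 keeps its S configuration because only its O–H bond is broken, and both C4 epimers cyclise to epimeric products that converge in step 15. The step needs C–O reductive elimination to outrun β-hydride elimination of the secondary alkoxide, which the bulky di-tert-butylbiarylphosphine, the crowded aryl group on palladium and the six-ring geometry should secure. The C4 oxygen is locked as a TIPS ether that can neither chelate palladium, be oxidised nor migrate to the C2 oxygen, and the trisubstituted prenyl alkenes offer only disfavoured 4-exo or 5-endo Heck modes.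

Step 14
Reactants: 18 (2S)-flavan-4-ol TIPS ether
Product: 19 (2S)-flavan-4-ol (both C4 epimers; full name in the list)
Conditions: TBAF (2 equiv), THF, rt → 45 °C
Reagents that add atoms: none
Why: Fluoride-induced cleavage of the Si–O bond, driven by the strong Si–F bond, frees the C4 hydroxyl as the only hydroxyl in the molecule, and the non-acidic medium keeps the electron-rich benzylic alcohol from ionising and leaves C2 and the MOM groups untouched.

Step 15
Reactants: 19 (2S)-flavan-4-ol
Product: 20 (2S)-flavanone tris(MOM) ether (full name in the list)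
Conditions: Dess–Martin periodinane (1.5 equiv), NaHCO3, CH2Cl2, 0 °C → rt
Reagents that add atoms: none
Why: Dess–Martin oxidation of the single secondary benzylic alcohol converts both C4 epimers into one flavanone under buffered conditions that cannot open the pyranone ring by retro-oxa-Michael reaction, so the S configuration at C2 should be kept.

Step 16
Reactants: 20 (2S)-flavanone tris(MOM) ether
Product: 21 isoamoritin
Conditions: HCl (1.25 M in MeOH), THF co-solvent, 0 °C → rt
Reagents that add atoms: none
Why: Acid-catalysed methanolysis of the three methoxymethyl acetals (transacetalisation to dimethoxymethane) at or near room temperature, conditions mild enough that the prenyl alkenes should not be protonated and the base-sensitive flavanone stereocentre at C2 is not epimerised.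

Compound list

1 | 3-bromo-4,5-dihydroxybenzaldehyde | O=Cc1cc(O)c(O)c(Br)c1 | starting material
2 | 3-bromo-5-hydroxy-4-methoxybenzaldehyde | COc1c(O)cc(C=O)cc1Br | intermediate
3 | 3-bromo-4-methoxy-5-(methoxymethoxy)benzaldehyde | COCOc1cc(C=O)cc(Br)c1OC | intermediate
4 | tributyl(3-methylbut-2-en-1-yl)stannane | CCCC[Sn](CCCC)(CCCC)CC=C(C)C | starting material
5 | 4-methoxy-3-(methoxymethoxy)-5-(3-methylbut-2-en-1-yl)benzaldehyde | COCOc1cc(C=O)cc(CC=C(C)C)c1OC | intermediate
6 | rac-1-[4-methoxy-3-(methoxymethoxy)-5-(3-methylbut-2-en-1-yl)phenyl]ethan-1-ol | COCOc1cc(C(C)O)cc(CC=C(C)C)c1OC | intermediate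
7 | 1-[4-methoxy-3-(methoxymethoxy)-5-(3-methylbut-2-en-1-yl)phenyl]ethan-1-one | COCOc1cc(C(C)=O)cc(CC=C(C)C)c1OC | intermediate
8 | 5-bromoresorcinol (5-bromobenzene-1,3-diol) | Oc1cc(O)cc(Br)c1 | starting material
9 | N-[(2-bromo-4,6-dihydroxyphenyl)methylidene]-N-methylmethanaminium chloride (not isolated) | C[N+](C)=Cc1c(O)cc(O)cc1Br.[Cl-] | intermediate
10 | 2-bromo-4,6-dihydroxybenzaldehyde | O=Cc1c(O)cc(O)cc1Br | intermediate
11 | 2-bromo-4,6-dihydroxy-3,5-diiodobenzaldehyde | O=Cc1c(O)c(I)c(O)c(I)c1Br | intermediate
12 | 2-bromo-3,5-diiodo-4,6-bis(methoxymethoxy)benzaldehyde | O=Cc1c(Br)c(I)c(OCOC)c(I)c1OCOC | intermediate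
13 | 2-bromo-4,6-bis(methoxymethoxy)-3,5-bis(3-methylbut-2-en-1-yl)benzaldehyde | O=Cc1c(Br)c(CC=C(C)C)c(OCOC)c(CC=C(C)C)c1OCOC | intermediate
14 | lithium 1-[4-methoxy-3-(methoxymethoxy)-5-(3-methylbut-2-en-1-yl)phenyl]ethen-1-olate (not isolated) | [Li+].[O-]C(=C)c1cc(OCOC)c(OC)c(CC=C(C)C)c1 | intermediate
15 | (3RS)-3-[2-bromo-4,6-bis(methoxymethoxy)-3,5-bis(3-methylbut-2-en-1-yl)phenyl]-3-hydroxy-1-[4-methoxy-3-(methoxymethoxy)-5-(3-methylbut-2-en-1-yl)phenyl]propan-1-one, racemic | O=C(CC(O)c1c(Br)c(CC=C(C)C)c(OCOC)c(CC=C(C)C)c1OCOC)c1cc(OCOC)c(OC)c(CC=C(C)C)c1 | intermediate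
16 | (3RS)-3-[2-bromo-4,6-bis(methoxymethoxy)-3,5-bis(3-methylbut-2-en-1-yl)phenyl]-1-[4-methoxy-3-(methoxymethoxy)-5-(3-methylbut-2-en-1-yl)phenyl]-3-[(triisopropylsilyl)oxy]propan-1-one, racemic | O=C(CC(O[Si](C(C)C)(C(C)C)C(C)C)c1c(Br)c(CC=C(C)C)c(OCOC)c(CC=C(C)C)c1OCOC)c1cc(OCOC)c(OC)c(CC=C(C)C)c1 | intermediate
17 | (1S,3RS)-3-[2-bromo-4,6-bis(methoxymethoxy)-3,5-bis(3-methylbut-2-en-1-yl)phenyl]-1-[4-methoxy-3-(methoxymethoxy)-5-(3-methylbut-2-en-1-yl)phenyl]-3-[(triisopropylsilyl)oxy]propan-1-ol, S at the free carbinol, both epimers at the silyloxy carbon | Brc1c(CC=C(C)C)c(OCOC)c(CC=C(C)C)c(OCOC)c1C(O[Si](C(C)C)(C(C)C)C(C)C)C[C@H](O)c1cc(OCOC)c(OC)c(CC=C(C)C)c1 | intermediate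
18 | (2S,4RS)-5,7-bis(methoxymethoxy)-2-[4-methoxy-3-(methoxymethoxy)-5-(3-methylbut-2-en-1-yl)phenyl]-6,8-bis(3-methylbut-2-en-1-yl)-4-[(triisopropylsilyl)oxy]chromane, both C4 epimers | COc1c(OCOC)cc([C@@H]2CC(O[Si](C(C)C)(C(C)C)C(C)C)c3c(OCOC)c(CC=C(C)C)c(OCOC)c(CC=C(C)C)c3O2)cc1CC=C(C)C | intermediate
19 | (2S,4RS)-5,7-bis(methoxymethoxy)-2-[4-methoxy-3-(methoxymethoxy)-5-(3-methylbut-2-en-1-yl)phenyl]-6,8-bis(3-methylbut-2-en-1-yl)chroman-4-ol, both C4 epimers | COc1c(OCOC)cc([C@@H]2CC(O)c3c(OCOC)c(CC=C(C)C)c(OCOC)c(CC=C(C)C)c3O2)cc1CC=C(C)C | intermediate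
20 | (2S)-5,7-bis(methoxymethoxy)-2-[4-methoxy-3-(methoxymethoxy)-5-(3-methylbut-2-en-1-yl)phenyl]-6,8-bis(3-methylbut-2-en-1-yl)chroman-4-one | COc1c(OCOC)cc([C@@H]2CC(=O)c3c(OCOC)c(CC=C(C)C)c(OCOC)c(CC=C(C)C)c3O2)cc1CC=C(C)C | intermediate
21 | isoamoritin, (2S)-5,7-dihydroxy-2-[3-hydroxy-4-methoxy-5-(3-methylbut-2-en-1-yl)phenyl]-6,8-bis(3-methylbut-2-en-1-yl)chroman-4-one | COc1c(O)cc([C@@H]2CC(=O)c3c(O)c(CC=C(C)C)c(O)c(CC=C(C)C)c3O2)cc1CC=C(C)C | target

Total step count: 16.
Longest linear sequence: 12 steps (steps 1–5, then 10–16); the A-ring branch (steps 6–9) joins at step 10.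

Steps most likely to fail

1. Step 13 (ring closure). Oxidative addition at the fully substituted C8a–Br carbon may be slow, so that β-hydride elimination from the palladium alkoxide (oxidation of the C2 carbinol with loss of bromine) or plain protodebromination overtakes C–O bond formation. The fallback sets out from 17 and comes back at 18. It is a copper(I)-catalysed Ullmann-type intramolecular O-arylation (CuI, 3,4,7,8-tetramethyl-1,10-phenanthroline, Cs2CO3, toluene, 110 °C). Copper alkoxides have no easy β-hydride elimination pathway, so the failing elementary step is removed and not merely tuned. It makes no new compound (F0).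

2. Step 9 (twofold prenylation). Chemoselectivity may be lost by insertion into the C–Br bond before the second, more hindered iodide has coupled, and allylic transposition during prenyl transfer would give 1,1-dimethylallyl groups. The fallback sets out from 10 and comes back at 13, avoiding iodides and tin.
   - Allyl bromide and K2CO3 in acetone should give 2-bromo-4,6-bis(prop-2-en-1-yloxy)benzaldehyde F1.
   - Heating in N,N-diethylaniline at about 190 °C should move both allyl groups to the only two free ring carbons by aromatic Claisen rearrangement (ortho, or para by Cope relay where the ortho carbon is filled), giving 2-bromo-4,6-dihydroxy-3,5-di(prop-2-en-1-yl)benzaldehyde F2.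
   - NaH and MOMCl should give 2-bromo-4,6-bis(methoxymethoxy)-3,5-di(prop-2-en-1-yl)benzaldehyde F3.
   - Olefin cross-metathesis with excess 2-methylbut-2-ene and the second-generation Grubbs catalyst in CH2Cl2 at 40 °C should convert both allyl groups into prenyl groups and deliver 13.

3. Step 16 (final deprotection). Protonation of a prenyl double bond may lead to addition of the neighbouring C7 or C5 hydroxyl (dimethylchroman ring formation) or of methanol, competing with acetal cleavage. The fallback sets out from 20 and comes back at 21 without Brønsted acid. TMSOTf with 2,2′-bipyridyl in CH2Cl2 at 0 °C → rt should exchange each aryl MOM group for a silyl group and give isoamoritin tris(trimethylsilyl) ether F4. Stirring F4 with aqueous methanol at rt should hydrolyse the aryl silyl ethers to 21.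

Further compounds

F0 | step 13 | none | none
F1 | step 9 | 2-bromo-4,6-bis(prop-2-en-1-yloxy)benzaldehyde | O=Cc1c(Br)cc(OCC=C)cc1OCC=C
F2 | step 9 | 2-bromo-4,6-dihydroxy-3,5-di(prop-2-en-1-yl)benzaldehyde | O=Cc1c(Br)c(CC=C)c(O)c(CC=C)c1O
F3 | step 9 | 2-bromo-4,6-bis(methoxymethoxy)-3,5-di(prop-2-en-1-yl)benzaldehyde | O=Cc1c(Br)c(CC=C)c(OCOC)c(CC=C)c1OCOC
F4 | step 16 | (2S)-2-[4-methoxy-3-(trimethylsilyloxy)-5-(3-methylbut-2-en-1-yl)phenyl]-6,8-bis(3-methylbut-2-en-1-yl)-5,7-bis(trimethylsilyloxy)chroman-4-one | COc1c(O[Si](C)(C)C)cc([C@@H]2CC(=O)c3c(O[Si](C)(C)C)c(CC=C(C)C)c(O[Si](C)(C)C)c(CC=C(C)C)c3O2)cc1CC=C(C)C
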